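**Plan**

1. Retrosynthesis (labdane locants: decalin C1–C10, side chain C11–C16 on C9, C17 on C8, C20 on C10; α is the face of ring B that carries H-5 and C20): the C14=C15 bond is saturated last; the O9–C13 bond and the C16 carbonyl are cut back together to a 3-substituted furan with a free C9–OH; C9–C11 is cut to an organocerium reagent and a C9 ketone; C1–C10 and C4–C5 are cut by a Diels–Alder reaction.
2. Forward: ring B is 2,6-dimethylbenzoquinone; ring A is annulated with 4-methylpenta-1,3-diene to give the cis-decalin; the furylethyl chain is added at C9; one photooxygenation operation then closes the tetrahydrofuran and sets the lactone oxidation level; hydrogenation ends the route.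
3. Enabling feature: C13 is C3 of the furan ring (C13–C14–C15–O–C16). In its singlet-oxygen endoperoxide the C15–O bond ionises to an oxocarbenium ion whose allylic terminus is tertiary C13. O9 sits three atoms away, so 5-exo capture closes the spiro-ether, and C16 keeps the peroxide oxygen that becomes the lactone carbonyl.
4. Stereochemistry: C5/C10 cis from the suprafacial cycloaddition, absolute sense from the chiral oxazaborolidinium catalyst; C8 by equilibration to the equatorial methyl; C9 by equatorial attack trans to that methyl; C6 by dissolving-metal reduction to the equatorial alcohol; C13 by a chiral phosphate in the key step.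

Key step: step 8

Remark: the target as written has H-5, C20, O6, C17 and O9 all on the α-face of a cis-fused decalin. The facial sense of the chiral catalysts in steps 1 and 8 is assigned by analogy with the accepted transition-state models; the mirror-image catalyst is used if either proves opposite.

**Route**

Step 1
Reactants: 1 2,6-dimethyl-1,4-benzoquinone; 2 4-methylpenta-1,3-diene
Product: 3 (4aS,8aR)-2,5,5,8a-tetramethyl-4a,5,8,8a-tetrahydronaphthalene-1,4-dione (cis-fused; labdane 5S,10R)
Conditions: 2 (3 equiv), oxazaborolidinium catalyst from (S)-3,3-diphenyl-1-(o-tolyl)tetrahydro-1H,3H-pyrrolo[1,2-c][1,3,2]oxazaborole and HNTf2 (20 mol %), CH2Cl2, −78 → −40 °C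
Reagents that add atoms: none
Why: Lewis-acid-catalysed Diels–Alder reaction of a quinone under chiral oxazaborolidinium catalysis: the cation binds the unhindered carbonyl oxygen (the future C6=O, flanked by two C–H), which makes the methyl-bearing carbon (C10) the electrophilic terminus, so the CH2 end of the diene (largest HOMO coefficient) bonds to C10 and the CMe2 end to C5 without creating vicinal quaternary centres; suprafacial addition puts H-5 and the C10 methyl cis, and the shielded face of the bound quinone decides the absolute configuration (5S,10R).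

Step 2
Reactants: 3 (4aS,8aR)-2,5,5,8a-tetramethyl-4a,5,8,8a-tetrahydronaphthalene-1,4-dione
Product: 4 (4R,4aS,8aR)-4-hydroxy-2,5,5,8a-tetramethyl-4a,5,8,8a-tetrahydronaphthalen-1(4H)-one (6β-hydroxy enone; labdane 5S,6R,10R)
Conditions: NaBH4, CeCl3·7H2O, MeOH, −78 °C
Reagents that add atoms: none
Why: Luche 1,2-reduction: hydride is delivered to the C6 carbonyl, which is flanked by two C–H carbons, in preference to the C9 carbonyl next to quaternary C10 and the C8 methyl, and from the convex α-face (6R carbinol); this centre is a temporary mask for C6 (re-oxidised in step 6) that also closes the enolisation path to C5.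

Step 3
Reactants: 4 (4R,4aS,8aR)-4-hydroxy-2,5,5,8a-tetramethyl-4a,5,8,8a-tetrahydronaphthalen-1(4H)-one
Product: 6 (2R,4R,4aS,8aR)-4-hydroxy-2,5,5,8a-tetramethyloctahydronaphthalen-1(2H)-one, via C8-epimeric hydroxy ketone 5 (not isolated)
Conditions: H2 (1 atm), Pd/C (10%), EtOAc, rt; filter; then NaOMe (0.2 equiv), MeOH, rt
Reagents that add atoms: none
Why: Heterogeneous catalytic hydrogenation of both C=C bonds, then base-mediated epimerisation α to the ketone: hydrogen should enter C8 from the convex face (axial methyl, 5), and enolisation towards C8, the only enolisable position now that C6 is a carbinol, moves the methyl to the equatorial 8α-position, cis to C20, in the chair that has C1 axial on ring B.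

Step 4
Reactants: 7 2-(furan-3-yl)ethan-1-ol
Product: 8 3-(2-iodoethyl)furan
Conditions: I2, PPh3, imidazole, CH2Cl2, 0 °C → rt
Reagents that add atoms: iodine, II
Why: Appel-type iodination of a primary alcohol by SN2 displacement of the alkoxyphosphonium ion; no stereocentre is involved.

Step 5
Reactants: 6 (2R,4R,4aS,8aR)-4-hydroxy-2,5,5,8a-tetramethyloctahydronaphthalen-1(2H)-one; 8 3-(2-iodoethyl)furan
Product: 11 (1R,2R,4R,4aS,8aR)-1-[2-(furan-3-yl)ethyl]-2,5,5,8a-tetramethyldecahydronaphthalene-1,4-diol, via 2-(furan-3-yl)ethyllithium 9 (not isolated), via 2-(furan-3-yl)ethylcerium dichloride 10 (not isolated)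
Conditions: 8 (2.5 equiv), t-BuLi (5 equiv), Et2O, −78 °C; anhydrous CeCl3, THF, −78 °C; then 6, −78 → −20 °C; aq NH4Cl
Reagents that add atoms: none
Why: Iodine–lithium exchange, transmetalation to cerium and 1,2-addition of the weakly basic organocerium reagent to the hindered, enolisable ketone (one equivalent is spent on the C6 hydroxyl): as in additions to 2,2,6-trisubstituted cyclohexanones the nucleophile should enter equatorially, trans to the equatorial C8 methyl, so C11 becomes equatorial (β) and the new C9 hydroxyl axial (α, 9R).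

Step 6
Reactants: 11 (1R,2R,4R,4aS,8aR)-1-[2-(furan-3-yl)ethyl]-2,5,5,8a-tetramethyldecahydronaphthalene-1,4-diol
Product: 12 (3R,4R,4aR,8aS)-4-[2-(furan-3-yl)ethyl]-4-hydroxy-3,4a,8,8-tetramethyloctahydronaphthalen-1(2H)-one (C6 ketone)
Conditions: Dess–Martin periodinane, NaHCO3, CH2Cl2, 0 °C → rt
Reagents that add atoms: none
Why: Dess–Martin oxidation of the secondary C6 carbinol; the tertiary C9 hydroxyl and the furan are inert, and the buffered, non-enolising medium leaves C5 untouched.

Step 7
Reactants: 12 (3R,4R,4aR,8aS)-4-[2-(furan-3-yl)ethyl]-4-hydroxy-3,4a,8,8-tetramethyloctahydronaphthalen-1(2H)-one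
Product: 13 (1R,2R,4S,4aS,8aR)-1-[2-(furan-3-yl)ethyl]-2,5,5,8a-tetramethyldecahydronaphthalene-1,4-diol (labdane 5S,6S,8R,9R,10R)
Conditions: Li, NH3(l), THF, MeOH (2 equiv), −78 °C; then NH4Cl
Reagents that add atoms: none
Why: Dissolving-metal reduction of the ketone, which gives the thermodynamically preferred equatorial alcohol: in the chair fixed by the equatorial C8 methyl and C11, the 6α-hydroxyl (6S, cis to H-5) is equatorial whereas its epimer would be syn-axial to C1; the non-conjugated furan is not reduced.

Step 8
Reactants: 13 (1R,2R,4S,4aS,8aR)-1-[2-(furan-3-yl)ethyl]-2,5,5,8a-tetramethyldecahydronaphthalene-1,4-diol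
Product: 16 (5S,6S,8R,9R,10R,13R)-6-acetoxy-9,13-epoxylabd-14-en-16,15-olide, via furan endoperoxide 14 (not isolated), via spirocyclic hydroperoxy acetal 15 (not isolated)
Conditions: O2, tetraphenylporphyrin (1 mol %), visible light, CH2Cl2, −78 °C; N2 purge; (R)-3,3′-bis(2,4,6-triisopropylphenyl)-1,1′-binaphthyl-2,2′-diyl hydrogen phosphate (5 mol %), −78 → −40 °C; then Ac2O, pyridine, DMAP (cat.), −40 °C → rt
Reagents that add atoms: dioxygen, O=O; acetic anhydride, CC(=O)OC(C)=O
Why: Proposed new method: singlet oxygen adds [4+2] across C16 and C15 of the furan to give endoperoxide 14; the phosphoric acid protonates the peroxide bridge and the C15–O bond ionises, the only mode that places the allylic positive charge on tertiary C13, and the C9 hydroxyl adds to C13 to give hydroperoxy acetal 15, whose C16–OOH is dehydrated by Ac2O/pyridine to the lactone carbonyl while O6 is acetylated. The closest known reactions are furan photooxygenation cascades in which a tethered hydroxyl captures the endoperoxide (spiroketal syntheses), chiral-phosphoric-acid-controlled spiroketalisation, and the Ac2O/amine dehydration of α-alkoxy hydroperoxides to esters. The tetrahydrofuran closes in the 5-exo-trig mode by attack of O9 on the allyl/oxocarbenium terminus; the dihydrofuranone ring is the furan ring itself and is not closed here. New stereocentre C13 is fixed by the face of the planar cation that O9 attacks: the substrate bias is small because C9 is flanked by C8 and C10, each carrying an equatorial methyl, so the chiral phosphate, hydrogen-bonded to O9–H and to the C16 peroxide, is the controlling element, while C16 is a transient centre that is erased. The step needs site selectivity (ionisation at C15–O, since ionisation at C16–O would lead to a six-membered 9,16-acetal), ring-size selectivity (five and not seven, set by the two-carbon tether) and chemoselectivity (O6–H cannot reach the cation and is only acetylated); the acid is quenched by pyridine before the product can re-ionise.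

Step 9
Reactants: 16 (5S,6S,8R,9R,10R,13R)-6-acetoxy-9,13-epoxylabd-14-en-16,15-olide
Product: 17 (5S,6S,8R,9R,10R,13R)-6-acetoxy-9,13-epoxylabdan-16,15-olide (target)
Conditions: H2 (1 atm), Rh/Al2O3 (5%), EtOAc, rt
Reagents that add atoms: none
Why: Heterogeneous hydrogenation of the electron-rich, disubstituted enol-lactone C14=C15 bond on a catalyst of low hydrogenolysis activity; no stereocentre is formed and the ester groups and the allylic-type C13–O9 bond should be untouched.

**Compound list**

1 | 2,6-dimethyl-1,4-benzoquinone | CC1=CC(=O)C=C(C)C1=O | starting material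
2 | 4-methylpenta-1,3-diene | CC(C)=CC=C | starting material
3 | (4aS,8aR)-2,5,5,8a-tetramethyl-4a,5,8,8a-tetrahydronaphthalene-1,4-dione | O=C1C=C(C)C(=O)[C@]2(C)CC=CC(C)(C)[C@H]12 | intermediate
4 | (4R,4aS,8aR)-4-hydroxy-2,5,5,8a-tetramethyl-4a,5,8,8a-tetrahydronaphthalen-1(4H)-one | O[C@@H]1C=C(C)C(=O)[C@]2(C)CC=CC(C)(C)[C@H]12 | intermediate
5 | (2S,4R,4aS,8aR)-4-hydroxy-2,5,5,8a-tetramethyloctahydronaphthalen-1(2H)-one (C8 epimer of 6) | O[C@@H]1C[C@H](C)C(=O)[C@]2(C)CCCC(C)(C)[C@H]12 | intermediate (not isolated)
6 | (2R,4R,4aS,8aR)-4-hydroxy-2,5,5,8a-tetramethyloctahydronaphthalen-1(2H)-one | O[C@@H]1C[C@@H](C)C(=O)[C@]2(C)CCCC(C)(C)[C@H]12 | intermediate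
7 | 2-(furan-3-yl)ethan-1-ol | OCCc1ccoc1 | starting material
8 | 3-(2-iodoethyl)furan | ICCc1ccoc1 | intermediate
9 | 2-(furan-3-yl)ethyllithium | [Li]CCc1ccoc1 | intermediate (not isolated)
10 | 2-(furan-3-yl)ethylcerium dichloride | Cl[Ce](Cl)CCc1ccoc1 | intermediate (not isolated)
11 | (1R,2R,4R,4aS,8aR)-1-[2-(furan-3-yl)ethyl]-2,5,5,8a-tetramethyldecahydronaphthalene-1,4-diol | O[C@@H]1C[C@@H](C)[C@](O)(CCc3ccoc3)[C@]2(C)CCCC(C)(C)[C@H]12 | intermediate
12 | (3R,4R,4aR,8aS)-4-[2-(furan-3-yl)ethyl]-4-hydroxy-3,4a,8,8-tetramethyloctahydronaphthalen-1(2H)-one | O=C1C[C@@H](C)[C@](O)(CCc3ccoc3)[C@]2(C)CCCC(C)(C)[C@H]12 | intermediate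
13 | (1R,2R,4S,4aS,8aR)-1-[2-(furan-3-yl)ethyl]-2,5,5,8a-tetramethyldecahydronaphthalene-1,4-diol | O[C@H]1C[C@@H](C)[C@](O)(CCc3ccoc3)[C@]2(C)CCCC(C)(C)[C@H]12 | intermediate
14 | endoperoxide of 13: 2,3,7-trioxabicyclo[2.2.1]hept-5-ene formed across C15/C16, attached through C13 (bridgehead epimers) | O[C@H]1C[C@@H](C)[C@](O)(CCC3=CC4OOC3O4)[C@]2(C)CCCC(C)(C)[C@H]12 | intermediate (not isolated)
15 | (5S,6S,8R,9R,10R,13R)-16-hydroperoxy-9,13:15,16-diepoxylabd-14-en-6-ol (C16 epimers) | O[C@H]1C[C@@H](C)[C@]2(CC[C@]3(C=COC3OO)O2)[C@]2(C)CCCC(C)(C)[C@H]12 | intermediate (not isolated)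
16 | (5S,6S,8R,9R,10R,13R)-6-acetoxy-9,13-epoxylabd-14-en-16,15-olide | CC(=O)O[C@H]1C[C@@H](C)[C@]2(CC[C@]3(C=COC3=O)O2)[C@]2(C)CCCC(C)(C)[C@H]12 | intermediate
17 | (5S,6S,8R,9R,10R,13R)-6-acetoxy-9,13-epoxylabdan-16,15-olide | CC(=O)O[C@H]1C[C@@H](C)[C@]2(CC[C@]3(CCOC3=O)O2)[C@]2(C)CCCC(C)(C)[C@H]12 | target

**Step count and risks**

Total steps: 9. Longest linear sequence: 8 (steps 1–3 and 5–9).

Steps most likely to fail:

1. Step 8. The endoperoxide may ionise at C16–O and be captured as the six-membered 9,16-acetal, may fragment before the hindered tertiary hydroxyl adds, or may close with little facial discrimination at C13. The fallback uses known reactions, sets out from 13 and comes back to the route at 17. Compound 13 is acetylated (Ac2O, pyridine, DMAP) to (5S,6S,8R,9R,10R)-6-acetoxy-15,16-epoxylabda-13(16),14-dien-9-ol F1. Sensitised photooxygenation in the presence of i-Pr2NEt (Kornblum–DeLaMare opening of the endoperoxide) gives the γ-hydroxybutenolide F2. Dess–Martin oxidation gives the 2-substituted maleic anhydride F3; either hydroxybutenolide regioisomer converges here. DBU-catalysed intramolecular oxa-Michael addition of the C9 hydroxyl to C13 (5-exo, reversible, so the spiro centre can equilibrate) gives the spiro succinic anhydride F4. LiBH(s-Bu)3 in THF at −78 °C should then reduce the less hindered C15 carbonyl, and acidic work-up closes the lactone to 17.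

2. Step 1. The Z-methyl of the diene disfavours the s-cis conformer, so the cycloaddition may be slow, the diene may oligomerise under the strong Lewis acid, and an uncatalysed background reaction may erode the enantioselectivity. The fallback sets out from 1 and 2 and comes back at 4. A BF3·OEt2-promoted (or 10 kbar) cycloaddition gives 3 together with its enantiomer, (4aR,8aS)-2,5,5,8a-tetramethyl-4a,5,8,8a-tetrahydronaphthalene-1,4-dione F5. Luche reduction gives 4 and its enantiomer, the (4S,4aR,8aS)-hydroxy enone F6. Candida antarctica lipase B with vinyl acetate should acetylate the (6R)-carbinol 4, the fast-reacting enantiomer by the empirical rule for lipases, to the acetate of 4 F7. F7 is separated from unreacted F6 and methanolysed (K2CO3, MeOH) to 4.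

3. Step 5. The ketone may enolise instead of adding the reagent, or the reagent may approach from the α-face (axial attack) and give the C9 epimer. The fallback sets out from 6 and comes back at 11; it sets C9 by the face of an epoxidation instead. Wittig methylenation (Ph3P=CH2, toluene, 90 °C) gives (1R,3R,4aR,8aS)-3,4a,8,8-tetramethyl-4-methylidenedecahydronaphthalen-1-ol F8. m-CPBA should epoxidise the exocyclic alkene from the α-face (axial and convex; the β-face is blocked by axial C1) to the spiro-epoxide F9. Copper-catalysed opening at C11 with (furan-3-yl)methylmagnesium chloride (CuI, THF, −30 °C) gives 11.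

**Further compounds**

F1 | step 8 | (5S,6S,8R,9R,10R)-6-acetoxy-15,16-epoxylabda-13(16),14-dien-9-ol | CC(=O)O[C@H]1C[C@@H](C)[C@](O)(CCc3ccoc3)[C@]2(C)CCCC(C)(C)[C@H]12
F2 | step 8 | (5S,6S,8R,9R,10R)-6-acetoxy-9,16-dihydroxylabd-13-en-15,16-olide (γ-hydroxybutenolide, C16 epimers) | CC(=O)O[C@H]1C[C@@H](C)[C@](O)(CCC3=CC(=O)OC3O)[C@]2(C)CCCC(C)(C)[C@H]12
F3 | step 8 | (5S,6S,8R,9R,10R)-6-acetoxy-9-hydroxylabd-13-ene-15,16-dioic anhydride | CC(=O)O[C@H]1C[C@@H](C)[C@](O)(CCC3=CC(=O)OC3=O)[C@]2(C)CCCC(C)(C)[C@H]12
F4 | step 8 | (5S,6S,8R,9R,10R,13R)-6-acetoxy-9,13-epoxylabdane-15,16-dioic anhydride | CC(=O)O[C@H]1C[C@@H](C)[C@]2(CC[C@]3(CC(=O)OC3=O)O2)[C@]2(C)CCCC(C)(C)[C@H]12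
F5 | step 1 | (4aR,8aS)-2,5,5,8a-tetramethyl-4a,5,8,8a-tetrahydronaphthalene-1,4-dione | O=C1C=C(C)C(=O)[C@@]2(C)CC=CC(C)(C)[C@@H]12
F6 | step 1 | (4S,4aR,8aS)-4-hydroxy-2,5,5,8a-tetramethyl-4a,5,8,8a-tetrahydronaphthalen-1(4H)-one | O[C@H]1C=C(C)C(=O)[C@@]2(C)CC=CC(C)(C)[C@@H]12
F7 | step 1 | (1R,4aR,8aS)-3,4a,8,8-tetramethyl-4-oxo-1,4,4a,5,8,8a-hexahydronaphthalen-1-yl acetate | CC(=O)O[C@@H]1C=C(C)C(=O)[C@]2(C)CC=CC(C)(C)[C@H]12
F8 | step 5 | (1R,3R,4aR,8aS)-3,4a,8,8-tetramethyl-4-methylidenedecahydronaphthalen-1-ol | O[C@@H]1C[C@@H](C)C(=C)[C@]2(C)CCCC(C)(C)[C@H]12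
F9 | step 5 | (1R,2R,4R,4aS,8aR)-2,5,5,8a-tetramethyloctahydro-2H-spiro[naphthalene-1,2'-oxiran]-4-ol | O[C@@H]1C[C@@H](C)[C@]2(CO2)[C@]2(C)CCCC(C)(C)[C@H]12
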